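By 20.0 h the grey run shows the split between two routes. From 15.0 h to 20.0 h the readings show target gaining 7 percentage points and side product 1 point, with a scatter of 1.5 points on each reading. Amber, with twice the starting material, still shows 7% side product at 6.00 h, about the percentage that grey shows at 5.00 h. These readings suggest that side product needs the partner and target does not.

| setting | grey | amber | eta | delta | beta | gamma | theta |
|---|---|---|---|---|---|---|---|
| starting material | 32 mM | 64 mM | 32 mM (fed, over 2.5 h) | 32 mM | 32 mM (fed, over 25 h) | 32 mM (fed, over 25 h) | 32 mM |
| partner | 32 mM | 32 mM | 32.0 mM | 32.0 mM (in portions, 2, over 25 h) | 32.0 mM | 32.0 mM | 32.0 mM |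
| temperature | 40 °C | 40 °C | 40 °C | 40 °C |  | 40 °C | 40 °C |
| remark | run made earlier | run made earlier | all else is in the flask from the start; the feed brings no volume worth counting | first portion at the start, last at 25 h | the addition at 10 °C, then warmed to 40 °C; the feed brings no volume worth counting | all else is in the flask from the start; the feed brings no volume worth counting | everything together at the start |
| time |  |  | 30 h | 30 h | 30 h | 30 h | 30 h |

- grey (time / h: target / %, side product / %): 5.00: 2, 7; 10.0: 8, 18; 15.0: 8, 25; 20.0: 15, 26
- amber (time / h: target / %, side product / %): 0.500: 3, 0; 1.00: 0, 1; 2.50: 2, 2; 6.00: 0, 7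

(standard deviation of a reading: 1.5 percentage points)

- the flask that comes out highest in share of target in target plus side product, or "all alike" when all lie within 1.5 percentage points (eta / delta / beta / gamma / theta / all alike)
- share of target in target plus side product at the end, eta
- share of target in target plus side product at the end, delta
- share of target in target plus side product at the end, beta
- share of target in target plus side product at the end, gamma
- share of target in target plus side product at the end, theta

- a reading or a percentage of target counts all its forms, free or not
- the earlier runs do not show what temperature does; that part of a forecast is a guess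

My own reckoning folds each recipe into one partner number, 0.500 for delta: the partner in the flask during the main reaction, divided by grey's partner charge. Delta starts with half the charge, and the other flasks have a number of 1.00. The selectivity, target per side product, reads 0.577 in grey at 20.0 h. Taking side product's pace as the first power of partner, I divide this by the partner number. Delta then gets odds of 1.15, a share of 53.5%, against grey's 36.6%. One number is not enough, though: grey's odds were 0.444 at 10.0 h, so age matters too, and the slowly fed gamma and beta should fall below theta and eta. My choice is delta.

The forecast differs. It chose theta at 47%, with eta 45%, delta 42%, gamma 35% and beta 17%, on the ground that “share of target depends mainly on how long product has aged”.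

The flasks give delta highest at 61.7%, then theta 40.5%, eta 39.9%, gamma 30.8% and beta 13.4%.

    starting material → intermediate A (k = 0.0710 h⁻¹, Ea = 110 kJ mol⁻¹)
    starting material + partner ⇌ intermediate B (K = 40.0 L mol⁻¹, k = 1.10 L mol⁻¹ h⁻¹, Ea = 63.0 kJ mol⁻¹, ΔH = −43.0 kJ mol⁻¹)
    starting material + partner → intermediate C (k = 4.10 L mol⁻¹ h⁻¹, Ea = 66.0 kJ mol⁻¹)
    intermediate A → target (k = 0.0320 h⁻¹, Ea = 93.0 kJ mol⁻¹)
    partner + intermediate C → side product (k = 6.50 L mol⁻¹ h⁻¹, Ea = 80.0 kJ mol⁻¹)
    intermediate B → decomposed reagent (k = 0.0310 h⁻¹, Ea = 94.0 kJ mol⁻¹)
    crystals ⇌ target, rate k7*(cs7 - [target]) while solid is left; crystals form when [target] > cs7 (solubility = 27.0 mM, k = 3.10 h⁻¹)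
    partner → decomposition product (k = 2.50 × 10⁻⁴ h⁻¹, Ea = 107 kJ mol⁻¹)
    (constants at 40 °C)

Until 25 h, delta ran on its first portion, and at 30.0 h it held target 29.6%, side product 18.3% and partner 47.5%, where theta held 22.4%, 32.9% and 15.0%. Delta's odds stand 2.37 times theta's, between the inverse partner number 2.00 and its square 4.00. Beta's neighbour with 13 mM of partner has a partner number of 0.406 and a share of 46.4%; its odds stand 5.59 times beta's, and the inverse number squared is 6.07.

The earlier runs and the new flask come from a simulation with made-up constants; the scatter is artificial.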